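Only C2 (formyl) and C5 (henicosyl) of the pyrrole ring bear substituents; C3 and C4 are plain CH. The ring is therefore cut at N1–C5 and C2–C3, so that a glycine ester supplies N1, C2 and the future formyl carbon, while a conjugated ynal supplies C3, C4, C5 and the chain. In a single operation the sulfonamide nitrogen of ethyl N-tosylglycinate adds to the chain-bearing alkyne carbon of tetracos-2-ynal, the glycinate carbon condenses with the aldehyde, and water is lost, delivering the aromatic ring. The ynal arises from 1-docosanol by two one-carbon homologations; ester-to-aldehyde adjustment under tosyl protection, then desulfonylation, completes the route.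

Key step: step 5

Remark: the target is achiral, so no stereocentre needs control; aldol adduct 11 is assumed to form as a diastereomer mixture, which is immaterial because both centres vanish on aromatisation (carbon count: C22 alcohol + one carbon from CBr4 + one from DMF = C24 ynal = C21 chain + C5, C4, C3).

Step 1
Reactants: 1 glycine ethyl ester hydrochloride; 2 4-toluenesulfonyl chloride
Product: 3 ethyl N-tosylglycinate
Conditions: Et3N (2.2 equiv), CH2Cl2, 0 °C → rt
Reagents that add atoms: none
Why: N-sulfonylation of the liberated primary amine (Schotten–Baumann-type) should stop at the mono-sulfonamide, whose remaining N–H is too weakly nucleophilic to react again.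

Step 2
Reactants: 4 1-docosanol
Product: 5 docosanal
Conditions: TEMPO (2,2,6,6-tetramethylpiperidin-1-oxyl, 10 mol %), PhI(OAc)2 (1.1 equiv), CH2Cl2, 30 °C
Reagents that add atoms: none
Why: TEMPO-catalysed oxidation through the oxoammonium species should stop at the aldehyde, since in anhydrous CH2Cl2 no aldehyde hydrate is available for further oxidation.

Step 3
Reactants: 5 docosanal; 6 carbon tetrabromide
Product: 7 1,1-dibromotricos-1-ene
Conditions: PPh3 (4 equiv), 6 (2 equiv), CH2Cl2, 0 °C → rt
Reagents that add atoms: none
Why: Corey–Fuchs dibromoolefination, in which the ylide Ph3P=CBr2 formed from PPh3 and CBr4 undergoes a Wittig reaction with the unhindered aliphatic aldehyde.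

Step 4
Reactants: 7 1,1-dibromotricos-1-ene
Product: 9 tetracos-2-ynal, via lithium tricos-1-ynide 8 (not isolated)
Conditions: n-BuLi (2.1 equiv), THF, −78 → 0 °C; DMF (3 equiv), −78 °C → rt; inverse quench into cold 10% aq KH2PO4/MTBE
Reagents that add atoms: N,N-dimethylformamide, CN(C)C=O; n-butyllithium, [Li]CCCC (supplies only the lithium of 8)
Why: Second stage of the Corey–Fuchs sequence (lithium–bromine exchange, Fritsch–Buttenberg–Wiechell-type rearrangement, deprotonation to acetylide 8) followed by formylation with DMF, the buffered inverse quench protonating dimethylamine so that it cannot add to the ynal.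

Step 5
Reactants: 3 ethyl N-tosylglycinate; 9 tetracos-2-ynal
Product: 12 ethyl 5-henicosyl-1-tosyl-1H-pyrrole-2-carboxylate, via sulfonamido enal 10 (not isolated), via hydroxypyrroline aldol adduct 11 (not isolated)
Conditions: 3 (1.2 equiv), Cs2CO3 (1.2 equiv), THF–MeCN 1:1, slow addition of 9, 0 °C → rt; filter, then p-TsOH·H2O (10 mol %), toluene, 50 °C
Reagents that add atoms: none
Why: Cs2CO3 deprotonates the sulfonamide N–H of 3 and the nitrogen anion adds to the chain-bearing alkyne carbon of 9 (N1–C5), the allenolate being protonated to the β-sulfonamido enal 10, in which anti addition and reversible isomerisation place nitrogen and formyl cis. The glycinate carbon of 10, acidified by the ester and the N-sulfonyl group, then adds to the aldehyde carbon (C2–C3) in a favoured 5-(enolexo)-exo-trig aldol closure to give 11, and loss of water, begun by base (E1cB) and completed by the acid treatment, aromatises the ring. The closest known reaction type is the Kenner-type aza-Michael/aldol cyclocondensation of N-sulfonylglycinates with conjugated enones, enals and ynones, of which an ynal is simply a further substrate. No stereocentre survives, the two transient ones of 11 being erased on aromatisation. The step needs nitrogen to attack the β-carbon and not the carbonyl, which the secondary sulfonamide secures because its carbonyl adduct is only a reversible hemiaminal that cannot dehydrate to an imine; it also needs water and not sulfinate to leave from 11, which is favoured because the planar enamide nitrogen holds the N–S bond near the ring plane, out of alignment with the C2 carbanion, and because the final dehydration is run under acid.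

Step 6
Reactants: 12 ethyl 5-henicosyl-1-tosyl-1H-pyrrole-2-carboxylate
Product: 13 (5-henicosyl-1-tosyl-1H-pyrrol-2-yl)methanol
Conditions: i-Bu2AlH (2.5 equiv), toluene–THF, −40 → 0 °C; aq potassium sodium tartrate
Reagents that add atoms: none
Why: Ester reduction with i-Bu2AlH should give the primary carbinol while the N-sulfonyl group stays inert at low temperature and keeps the hydroxymethylpyrrole from ionising to an azafulvene.

Step 7
Reactants: 13 (5-henicosyl-1-tosyl-1H-pyrrol-2-yl)methanol
Product: 14 5-henicosyl-1-tosyl-1H-pyrrole-2-carbaldehyde
Conditions: activated MnO2 (15 equiv), CH2Cl2, rt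
Reagents that add atoms: none
Why: MnO2 oxidation of a heteroaryl (benzylic-type) carbinol should stop at the aldehyde and leave the sulfonamide and the saturated chain untouched.

Step 8
Reactants: 14 5-henicosyl-1-tosyl-1H-pyrrole-2-carbaldehyde
Product: 15 5-henicosyl-1H-pyrrole-2-carbaldehyde
Conditions: K2CO3 (2 equiv), MeOH–THF 1:1, rt → 40 °C; aq NH4Cl
Reagents that add atoms: none
Why: Nucleophilic N-desulfonylation, in which methoxide attacks sulfur and expels the 2-formylpyrrolide, a stabilised vinylogous amide anion that is protonated to the target.

Compound list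
1 | glycine ethyl ester hydrochloride | CCOC(=O)CN.Cl | starting material
2 | 4-toluenesulfonyl chloride | Cc1ccc(cc1)S(=O)(=O)Cl | starting material
3 | ethyl N-tosylglycinate | CCOC(=O)CNS(=O)(=O)c1ccc(C)cc1 | intermediate
4 | 1-docosanol | CCCCCCCCCCCCCCCCCCCCCCO | starting material
5 | docosanal | CCCCCCCCCCCCCCCCCCCCCC=O | intermediate
6 | carbon tetrabromide | BrC(Br)(Br)Br | starting material
7 | 1,1-dibromotricos-1-ene | CCCCCCCCCCCCCCCCCCCCCC=C(Br)Br | intermediate
8 | lithium tricos-1-ynide | CCCCCCCCCCCCCCCCCCCCCC#C[Li] | intermediate (not isolated)
9 | tetracos-2-ynal | CCCCCCCCCCCCCCCCCCCCCC#CC=O | intermediate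
10 | ethyl N-[(2Z)-1-oxotetracos-2-en-3-yl]-N-tosylglycinate | CCCCCCCCCCCCCCCCCCCCC/C(=C/C=O)N(CC(=O)OCC)S(=O)(=O)c1ccc(C)cc1 | intermediate (not isolated)
11 | ethyl 5-henicosyl-3-hydroxy-1-tosyl-2,3-dihydro-1H-pyrrole-2-carboxylate (racemic diastereomer mixture) | CCCCCCCCCCCCCCCCCCCCCC1=CC(O)C(C(=O)OCC)N1S(=O)(=O)c2ccc(C)cc2 | intermediate (not isolated)
12 | ethyl 5-henicosyl-1-tosyl-1H-pyrrole-2-carboxylate | CCCCCCCCCCCCCCCCCCCCCc1ccc(C(=O)OCC)n1S(=O)(=O)c2ccc(C)cc2 | intermediate
13 | (5-henicosyl-1-tosyl-1H-pyrrol-2-yl)methanol | CCCCCCCCCCCCCCCCCCCCCc1ccc(CO)n1S(=O)(=O)c2ccc(C)cc2 | intermediate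
14 | 5-henicosyl-1-tosyl-1H-pyrrole-2-carbaldehyde | CCCCCCCCCCCCCCCCCCCCCc1ccc(C=O)n1S(=O)(=O)c2ccc(C)cc2 | intermediate
15 | 5-henicosyl-1H-pyrrole-2-carbaldehyde | CCCCCCCCCCCCCCCCCCCCCc1ccc(C=O)[nH]1 | target

Total step count: 8. Longest linear sequence: 7 steps (steps 2 to 8, from 1-docosanol 4 to target 15); step 1 is a one-step side branch.

Steps most likely to fail

1. Step 5. Base-triggered self-condensation of the ynal may outrun the conjugate addition, or sulfinate may be expelled from the aldol adduct in place of water. Fallback: the ring is built at the enal oxidation level, where sulfinate loss becomes the aromatising event. Setting out from docosanal 5 and sulfonamide 3, a Wittig reaction of 5 with Ph3P=CHCHO in toluene at 80 °C should give (E)-tetracos-2-enal F1. With DBU (1,8-diazabicyclo[5.4.0]undec-7-ene) in THF, 3 and F1 should undergo the classical Kenner aza-Michael/aldol sequence to ethyl 5-henicosyl-3-hydroxy-1-tosylpyrrolidine-2-carboxylate F2. POCl3 in pyridine should dehydrate this to ethyl 5-henicosyl-1-tosyl-2,5-dihydro-1H-pyrrole-2-carboxylate F3. NaOEt in EtOH should then eliminate 4-toluenesulfinate and, after tautomerisation, give ethyl 5-henicosyl-1H-pyrrole-2-carboxylate F4. N-sulfonylation of F4 (NaH, TsCl, THF) returns to the route at 12.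

2. Step 4. The lithium–bromine exchange and rearrangement may stay incomplete if the long-chain substrate precipitates at low temperature, and dimethylamine released on quench may add to the triple bond. Fallback: setting out from dibromoolefin 7, acetylide 8 is generated as before but trapped with paraformaldehyde, which should give tetracos-2-yn-1-ol F5 as a stable, purifiable solid. Oxidation of F5 with MnO2 in CH2Cl2 rejoins the route at ynal 9, and no amine is ever present together with the ynal.

3. Step 6. Hydride attack at sulfur or nitrogen-to-oxygen sulfonyl transfer in the aluminium alkoxide may remove the protecting group early, after which the unprotected hydroxymethylpyrrole would self-condense. Fallback: the ester carbon is discarded and the formyl group is introduced by electrophilic substitution. Setting out from 12, heating with NaOH in ethylene glycol at about 170 °C should saponify the ester, cleave the N-sulfonyl group and decarboxylate the resulting 5-henicosyl-1H-pyrrole-2-carboxylic acid F6 in the same flask to 2-henicosyl-1H-pyrrole F7. Vilsmeier–Haack formylation of F7 (POCl3, DMF, 0 °C → rt; aq NaOAc) at the free α-position should give the target directly, returning to the route at 15.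

Further compounds
F1 | step 5 | (E)-tetracos-2-enal | CCCCCCCCCCCCCCCCCCCCC/C=C/C=O
F2 | step 5 | ethyl 5-henicosyl-3-hydroxy-1-tosylpyrrolidine-2-carboxylate (racemic diastereomer mixture) | CCCCCCCCCCCCCCCCCCCCCC1CC(O)C(C(=O)OCC)N1S(=O)(=O)c2ccc(C)cc2
F3 | step 5 | ethyl 5-henicosyl-1-tosyl-2,5-dihydro-1H-pyrrole-2-carboxylate (racemic diastereomer mixture) | CCCCCCCCCCCCCCCCCCCCCC1C=CC(C(=O)OCC)N1S(=O)(=O)c2ccc(C)cc2
F4 | step 5 | ethyl 5-henicosyl-1H-pyrrole-2-carboxylate | CCCCCCCCCCCCCCCCCCCCCc1ccc(C(=O)OCC)[nH]1
F5 | step 4 | tetracos-2-yn-1-ol | CCCCCCCCCCCCCCCCCCCCCC#CCO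
F6 | step 6 | 5-henicosyl-1H-pyrrole-2-carboxylic acid | CCCCCCCCCCCCCCCCCCCCCc1ccc(C(=O)O)[nH]1
F7 | step 6 | 2-henicosyl-1H-pyrrole | CCCCCCCCCCCCCCCCCCCCCc1ccc[nH]1
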